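**Retrosynthetic overview**
- The strategy rests on ring B, the 2,4-dibromophenoxy ring: its carbons C2'(Br)–C3'(H)–C4'(Br)–C5'(H) are C3–C4–C5–C6 of 3,5-dibromo-2-pyrone, so only C1'(O) and C6'(H) have to be added, as the two alkyne carbons of an aryl ethynyl ether.
- Cutting C1'–C2' and C5'–C6' (Diels–Alder, then loss of CO2) gives 3,5-dibromo-2-pyrone and 1,5-dibromo-3-(ethynyloxy)-2-methoxybenzene; the diaryl ether oxygen is already in place as the ynol ether oxygen.
- The ynol ether comes from the 2-bromovinyl ether (loss of HBr), that from the aryl vinyl ether (Br2, then loss of HBr), and that from 3,5-dibromo-2-methoxyphenol by transfer vinylation.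
- The phenol comes from 3,5-dibromo-2-methoxybenzaldehyde (Baeyer–Villiger) and that from 3,5-dibromosalicylaldehyde (O-methylation).
- Ring order: ring A (the dibromoanisole ring) is bought fully substituted; ring B is the only ring formed, in the last step.

Key step: step 6

Remark: the target has no stereogenic element, so the "single enantiomer" requirement needs no stereocontrol; 3,5-dibromo-2-pyrone is taken as purchasable.

**Step 1**
Reactants: 1 3,5-dibromosalicylaldehyde
Product: 2 3,5-dibromo-2-methoxybenzaldehyde
Conditions: MeI, K2CO3, DMF, rt
Reagents that add atoms: iodomethane, CI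
Why: Williamson O-methylation of an acidic phenol is routine, and neither the aldehyde nor the aryl bromides react with carbonate and MeI.

**Step 2**
Reactants: 2 3,5-dibromo-2-methoxybenzaldehyde
Product: 4 3,5-dibromo-2-methoxyphenol, via aryl formate 3 (not isolated)
Conditions: mCPBA, CH2Cl2, reflux; aq. Na2SO3/NaHCO3 wash; then K2CO3 (cat.), MeOH, rt
Reagents that add atoms: meta-chloroperoxybenzoic acid, OOC(=O)c1cccc(Cl)c1
Why: In this Baeyer–Villiger oxidation the ortho-methoxyaryl group should migrate in preference to hydrogen in the Criegee adduct, and the resulting aryl formate is cleaved by mild methanolysis that leaves the aryl bromides alone.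

**Step 3**
Reactants: 4 3,5-dibromo-2-methoxyphenol
Product: 5 1,5-dibromo-3-(ethenyloxy)-2-methoxybenzene
Conditions: vinyl acetate (3 equiv), [Ir(cod)Cl]2 (2 mol%), Na2CO3 (0.6 equiv), toluene, 100 °C
Reagents that add atoms: vinyl acetate, C=COC(C)=O
Why: Iridium-catalysed transfer vinylation (phenoxide addition to iridium-bound vinyl acetate, then β-acetoxy elimination) is an established route to aryl vinyl ethers, and the phosphine-free iridium(I) catalyst should not insert into aryl C–Br bonds.

**Step 4**
Reactants: 5 1,5-dibromo-3-(ethenyloxy)-2-methoxybenzene
Product: 7 1,5-dibromo-3-[(2-bromoethenyl)oxy]-2-methoxybenzene (Z/E mixture), via 1,2-dibromoethyl ether 6 (not isolated)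
Conditions: Br2 (1.0 equiv), CH2Cl2, −78 °C; then DBU (1.5 equiv), −78 °C to rt
Reagents that add atoms: bromine, BrBr
Why: Electrophilic bromine addition to the enol ether double bond is much faster than substitution on the deactivated arene, and DBU dehydrobromination of the α-bromo ether (the bromination–elimination sequence used to make 2-bromo enol ethers) expels the labile α-bromide to give the β-bromovinyl ether.

**Step 5**
Reactants: 7 1,5-dibromo-3-[(2-bromoethenyl)oxy]-2-methoxybenzene
Product: 8 1,5-dibromo-3-(ethynyloxy)-2-methoxybenzene
Conditions: KOtBu (2.2 equiv), THF, −78 °C to 0 °C; cold pH 7 buffer work-up; kept cold in toluene and used at once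
Reagents that add atoms: none
Why: Base-induced 1,2-dehydrobromination of a 2-bromovinyl ether is the classical entry to alkynyl ethers (anti elimination from the Z isomer, the slower syn path from the E isomer on warming), and tert-butoxide at low temperature is too weak to metalate the ring or form arynes.

**Step 6**
Reactants: 8 1,5-dibromo-3-(ethynyloxy)-2-methoxybenzene; 9 3,5-dibromo-2H-pyran-2-one
Product: 11 1,5-dibromo-3-(2,4-dibromophenoxy)-2-methoxybenzene (target), via bicyclic lactone 10 (not isolated)
Conditions: 9 (1.5 equiv), BHT (cat.), toluene, 100 °C, slow addition of 8, vented to release CO2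
Reagents that add atoms: none
Why: The electron-poor pyrone diene (C3=C4–C5=C6) and the electron-rich ynol ether should combine in an inverse-demand Diels–Alder reaction in which the nucleophilic terminal alkyne carbon bonds to C6, the δ-carbon of the dienoate, so that the oxygen-bearing carbon bonds to C3. The 2-oxabicyclo[2.2.2]octadienone 10 then loses CO2 by an irreversible retro-[4+2] that is driven by aromatisation, so no oxidant is needed. The closest known reaction type is the pyrone–alkyne cycloaddition/decarboxylation route to benzenes, and the same orientation (donor-bearing carbon next to C3) is found in adducts of 3-bromo- and 3,5-dibromo-2-pyrone with enol ethers. Ring B is closed by intermolecular [4+2] cycloaddition that forms C1'–C2' and C5'–C6' in one operation. No stereocentre survives, since the two bridgehead centres of 10 become aromatic carbons. The step needs regioselectivity (2,4- and not 3,5-dibromophenoxy), which the matched polarisation of the two partners should secure, and chemoselectivity for four C–Br bonds, which is given because no metal, base or nucleophile is present.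

**Compound list**
1 | 3,5-dibromosalicylaldehyde | O=Cc1cc(Br)cc(Br)c1O | starting material
2 | 3,5-dibromo-2-methoxybenzaldehyde | COc1c(Br)cc(Br)cc1C=O | intermediate
3 | 3,5-dibromo-2-methoxyphenyl formate | COc1c(Br)cc(Br)cc1OC=O | intermediate (not isolated)
4 | 3,5-dibromo-2-methoxyphenol | COc1c(Br)cc(Br)cc1O | intermediate
5 | 1,5-dibromo-3-(ethenyloxy)-2-methoxybenzene | COc1c(Br)cc(Br)cc1OC=C | intermediate
6 | rac-1,5-dibromo-3-(1,2-dibromoethoxy)-2-methoxybenzene | COc1c(Br)cc(Br)cc1OC(Br)CBr | intermediate (not isolated)
7 | 1,5-dibromo-3-[(2-bromoethenyl)oxy]-2-methoxybenzene (Z isomer drawn; E isomer also expected and carried on) | COc1c(Br)cc(Br)cc1O/C=C\Br | intermediate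
8 | 1,5-dibromo-3-(ethynyloxy)-2-methoxybenzene | COc1c(Br)cc(Br)cc1OC#C | intermediate
9 | 3,5-dibromo-2H-pyran-2-one | O=C1OC=C(Br)C=C1Br | starting material
10 | rac-4,7-dibromo-5-(3,5-dibromo-2-methoxyphenoxy)-2-oxabicyclo[2.2.2]octa-5,7-dien-3-one | O=C1OC2C=C(Oc3cc(Br)cc(Br)c3OC)C1(Br)C=C2Br | intermediate (not isolated)
11 | 1,5-dibromo-3-(2,4-dibromophenoxy)-2-methoxybenzene | COc1c(Br)cc(Br)cc1Oc1ccc(Br)cc1Br | target

**Step count**
Total steps: 6. Longest linear sequence: 6 steps (1 to 11); pyrone 9 enters in step 6.

**Steps most likely to fail**

Step 6. The terminal ynol ether may oligomerise thermally faster than it is trapped by the pyrone, and the electron-poor aryloxy group polarises the alkyne less than an alkoxy group, so some addition in the reverse orientation (leading to a 3,5-dibromophenoxy ring) could occur. The fallback sets out from phenol 4 and returns at 11. 1,3-Dibromobenzene would be treated with iodyl sulfate in concentrated sulfuric acid and then with sodium chloride to give bis(2,4-dibromophenyl)iodonium chloride F1. The sodium phenoxide of 4 (NaOH, water/dioxane, 80 °C) would then be O-arylated by F1 through ligand coupling at iodine(III), which should give 11 directly, with the bromine pattern of ring B fixed by the iodonium salt.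

Step 5. Syn elimination from the E isomer may stay incomplete, and the ynol ether may hydrate or oligomerise during work-up and concentration. The fallback sets out from bromovinyl ether 7 and returns at 11, avoiding the free ynol ether by using 7 as an alkyne equivalent. Heating 7 with pyrone 9 in toluene (110–130 °C, sealed tube) should give, with the same orientation, 4,6,7-tribromo-5-(3,5-dibromo-2-methoxyphenoxy)-2-oxabicyclo[2.2.2]oct-7-en-3-one F2. At that temperature F2 should lose CO2 to give 1,5-dibromo-2-methoxy-3-[(2,4,6-tribromocyclohexa-2,4-dien-1-yl)oxy]benzene F3. DBU would then remove HBr across C1–C6 of that ring, bromide being a far better leaving group than the aryloxide, and so aromatise it to 11.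

Step 3. The acidic, hindered phenoxide may be O-acetylated by vinyl acetate instead of vinylated, or may turn the iridium catalyst over slowly through chelation by the two adjacent oxygens. The fallback sets out from phenol 4 and returns at 5. Alkylation of 4 with excess 1,2-dibromoethane (K2CO3, MeCN, reflux) should give 1,5-dibromo-3-(2-bromoethoxy)-2-methoxybenzene F4. E2 elimination of F4 with KOtBu in THF at 0 °C to rt should then give vinyl ether 5 without any transition metal.

**Further compounds**
F1 | step 6 | bis(2,4-dibromophenyl)iodonium chloride | Brc1ccc([I+]c2ccc(Br)cc2Br)c(Br)c1.[Cl-]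
F2 | step 5 | 4,6,7-tribromo-5-(3,5-dibromo-2-methoxyphenoxy)-2-oxabicyclo[2.2.2]oct-7-en-3-one (racemic, diastereomer mixture) | O=C1OC2C(Br)C(Oc3cc(Br)cc(Br)c3OC)C1(Br)C=C2Br
F3 | step 5 | 1,5-dibromo-2-methoxy-3-[(2,4,6-tribromocyclohexa-2,4-dien-1-yl)oxy]benzene (racemic, diastereomer mixture) | BrC1C=C(Br)C=C(Br)C1Oc1cc(Br)cc(Br)c1OC
F4 | step 3 | 1,5-dibromo-3-(2-bromoethoxy)-2-methoxybenzene | COc1c(Br)cc(Br)cc1OCCBr
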